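**Retrosynthetic overview**
- Target 7 ← dialdehyde 5. Both hydroxyls (C1–OH on the 3,4,5-tribromo ring A, C6'–OH on the 3',5'-dibromo ring B) lie ortho to the bridging oxygen (C2–O–C1'), so each is traced back to a formyl group; the C1–O and C6'–O bonds come from a double Baeyer–Villiger/Dakin oxygen insertion.
- 5 ← phenol 3 + fluoroaldehyde 4. The ether bond O–C1' is made by SNAr, with the ring-B formyl group activating the ortho fluoride.
- 3 ← 1 + bromine 2. C3–Br and C5–Br are introduced by hydroxyl-directed bromination (ortho and para to OH, both meta to CHO).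
- No ring is formed: both benzene rings are bought. The two formyl groups first direct and activate, then become the hydroxyls.

Key step: step 3

Remark: the target has no stereocentre and no hindered axis (the diaryl ether rotates freely), so it is achiral and no stereocontrol is needed.

**Step 1**
Reactants: 1 4-bromo-2-hydroxybenzaldehyde; 2 bromine
Product: 3 3,4,5-tribromo-2-hydroxybenzaldehyde
Conditions: Br2 (2.2 equiv), NaOAc, AcOH, rt → 50 °C; aq. NaHSO3 quench
Reagents that add atoms: bromine (compound 2), BrBr
Why: Electrophilic aromatic bromination in which the hydroxyl directs to its para (C5) and ortho (C3) positions, both of which are also meta to the formyl group, so the two directing effects agree and C6 (meta to OH, ortho to CHO) should stay untouched.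

**Step 2**
Reactants: 3 3,4,5-tribromo-2-hydroxybenzaldehyde; 4 2,4-dibromo-6-fluorobenzaldehyde
Product: 5 3,4,5-tribromo-2-(3,5-dibromo-2-formylphenoxy)benzaldehyde
Conditions: K2CO3, dry DMF, 80–100 °C, N2
Reagents that add atoms: none
Why: Nucleophilic aromatic substitution (addition–elimination) in which the phenoxide of 3 adds to the fluorine-bearing carbon of 4, the Meisenheimer complex being stabilised by the ortho formyl group and the two meta bromines, while fluoride leaves far faster than the ring bromides and dry carbonate avoids Cannizzaro chemistry.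

**Step 3**
Reactants: 5 3,4,5-tribromo-2-(3,5-dibromo-2-formylphenoxy)benzaldehyde
Product: 7 3,4,5-tribromo-2-(3,5-dibromo-2-hydroxyphenoxy)phenol, via diformate 6 (not isolated)
Conditions: mCPBA (excess), TFA (cat.), CH2Cl2, 0 °C → reflux; aq. Na2S2O3; then HCl (cat.), MeOH, rt
Reagents that add atoms: mCPBA (3-chloroperbenzoic acid), O=C(OO)c1cccc(Cl)c1
Why: The peracid adds to each protonated formyl group to give a Criegee peroxyhemiacetal, the ring carbon then shifts from carbon to the peroxide oxygen with loss of 3-chlorobenzoic acid, forming the C1–O and C6'–O bonds as aryl formates, and acidic methanolysis frees the two phenols once the oxidant has been destroyed. The closest known reaction type is the Baeyer–Villiger (Dakin-type) oxidation of ortho-alkoxy- and ortho-aryloxybenzaldehydes to phenols through their formates. No ring is closed and no stereocentre is created. The selectivity needed is aryl over hydride migration in both Criegee adducts; it should be secured by the ether oxygen ortho to each migrating carbon (on C2 for ring A, on C1' for ring B), whose lone pair supports the electron-poor ipso carbon in the transition state, by the twist the ortho substituents impose on the adduct, and by acidic conditions that keep the adduct protonated, since its oxyanion would favour hydride shift to the benzoic acid. Keeping both phenols masked as formates until the peracid is quenched should protect them from over-oxidation.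

**Compound list**
1 | 4-bromo-2-hydroxybenzaldehyde | O=Cc1ccc(Br)cc1O | starting material
2 | bromine | BrBr | starting material
3 | 3,4,5-tribromo-2-hydroxybenzaldehyde | O=Cc1cc(Br)c(Br)c(Br)c1O | intermediate
4 | 2,4-dibromo-6-fluorobenzaldehyde | O=Cc1c(F)cc(Br)cc1Br | starting material
5 | 3,4,5-tribromo-2-(3,5-dibromo-2-formylphenoxy)benzaldehyde | O=Cc1cc(Br)c(Br)c(Br)c1Oc1cc(Br)cc(Br)c1C=O | intermediate
6 | 3,4,5-tribromo-2-[3,5-dibromo-2-(formyloxy)phenoxy]phenyl formate | O=COc1cc(Br)c(Br)c(Br)c1Oc1cc(Br)cc(Br)c1OC=O | intermediate
7 | 3,4,5-tribromo-2-(3,5-dibromo-2-hydroxyphenoxy)phenol | Oc1cc(Br)c(Br)c(Br)c1Oc1cc(Br)cc(Br)c1O | target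

**Total step count:** 3
**Longest linear sequence:** 3 steps (1 → 3 → 5 → 7)

**Steps most likely to fail**

Step 3. Hydride instead of aryl migration may take over in one or both Criegee adducts, most likely on the more electron-poor tribrominated ring, which would carry the formyl carbon to the carboxylic acid level. The fallback sets out from 5 and comes back at 7. Methylmagnesium bromide (THF, −78 → 0 °C) should add to both formyl groups to give 1-[3,4,5-tribromo-2-[3,5-dibromo-2-(1-hydroxyethyl)phenoxy]phenyl]ethanol F1, a stereoisomer mixture whose centres are removed in the next operation. Dess–Martin periodinane (CH2Cl2, rt) should then give 1-[3,4,5-tribromo-2-(2-acetyl-3,5-dibromophenoxy)phenyl]ethanone F2. Baeyer–Villiger oxidation of the two aryl methyl ketones with trifluoroperacetic acid (TFAA, urea–H2O2, Na2HPO4, CH2Cl2) has only methyl as competing migrating group, so aryl shift should dominate and give 2-(2-acetoxy-3,5-dibromophenoxy)-3,4,5-tribromophenyl acetate F3. Methanolysis (HCl cat., MeOH) should then deliver 7.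

Step 2. Addition of the hindered, weakly basic phenoxide may be slow, so that displacement of an activated ring bromide or base-induced degradation of the aldehydes competes at the temperature required. The fallback sets out from 3 and comes back at 5. Acetalisation with ethylene glycol (TsOH cat., toluene, Dean–Stark) should give 2,3,4-tribromo-6-(1,3-dioxolan-2-yl)phenol F4, whose phenoxide is more basic and no longer tied up by the ortho carbonyl. Reaction with 4 (Cs2CO3, DMF, 60–80 °C) should give 2,4-dibromo-6-[2,3,4-tribromo-6-(1,3-dioxolan-2-yl)phenoxy]benzaldehyde F5. Aqueous HCl in THF at rt should then unmask the second aldehyde and return 5.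

Step 1. Bromination may stall after the first substitution at C5, and forcing the crowded C3 position may bring ipso attack at the formyl-bearing carbon (bromodeformylation) or oxidation of the aldehyde. The fallback sets out from bromine 2, used on commercial methyl 4-bromo-2-hydroxybenzoate (COC(=O)c1ccc(Br)cc1O) in place of 1, and comes back at 3. Bromination (Br2, NaOAc, AcOH, up to 80 °C), which can be pushed harder because no formyl group is at risk, should give methyl 3,4,5-tribromo-2-hydroxybenzoate F6. Reduction with DIBAL-H (excess, THF/toluene, −78 → 0 °C) should give 2,3,4-tribromo-6-(hydroxymethyl)phenol F7. Selective benzylic oxidation with MnO2 (CH2Cl2, rt) should then give 3.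

**Further compounds**
F1 | step 3 | 1-[3,4,5-tribromo-2-[3,5-dibromo-2-(1-hydroxyethyl)phenoxy]phenyl]ethanol (stereoisomer mixture) | CC(O)c1cc(Br)c(Br)c(Br)c1Oc1cc(Br)cc(Br)c1C(C)O
F2 | step 3 | 1-[3,4,5-tribromo-2-(2-acetyl-3,5-dibromophenoxy)phenyl]ethanone | CC(=O)c1cc(Br)c(Br)c(Br)c1Oc1cc(Br)cc(Br)c1C(C)=O
F3 | step 3 | 2-(2-acetoxy-3,5-dibromophenoxy)-3,4,5-tribromophenyl acetate | CC(=O)Oc1cc(Br)c(Br)c(Br)c1Oc1cc(Br)cc(Br)c1OC(C)=O
F4 | step 2 | 2,3,4-tribromo-6-(1,3-dioxolan-2-yl)phenol | Oc1c(Br)c(Br)c(Br)cc1C1OCCO1
F5 | step 2 | 2,4-dibromo-6-[2,3,4-tribromo-6-(1,3-dioxolan-2-yl)phenoxy]benzaldehyde | O=Cc1c(Br)cc(Br)cc1Oc1c(Br)c(Br)c(Br)cc1C1OCCO1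
F6 | step 1 | methyl 3,4,5-tribromo-2-hydroxybenzoate | COC(=O)c1cc(Br)c(Br)c(Br)c1O
F7 | step 1 | 2,3,4-tribromo-6-(hydroxymethyl)phenol | OCc1cc(Br)c(Br)c(Br)c1O
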